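**Retrosynthetic overview**
- Target ⇐ hydrogenolysis of its hexabenzyl ether; the C3/C4 configuration (each aroyl cis to its neighbouring aryl) ⇐ kinetic double protonation of the bis-enolate of the all-trans (2S,3S,4S,5S) tetrahydrofuran, in which C2 and C5 are already correct.
- All-trans tetrahydrofuran (the only ring made) ⇐ intramolecular oxa-Michael addition of a β-hydroxy ketone onto the neighbouring benzylidene ketone.
- The carbinol centre ⇐ copper-catalysed asymmetric conjugate borylation and oxidation of an achiral bis(benzylidene) 1,4-diketone.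
- Bis(benzylidene) diketone ⇐ 1,4-diaryl-1,4-diketone + two units of an aryl aldehyde dimethyl acetal; diketone ⇐ two units of an aryl Grignard reagent + succinic bis-Weinreb amide.
- Ring order: the four benzene rings are bought; the tetrahydrofuran is closed third from last.

Assumption: the target SMILES corresponds to the (2S,3R,4R,5S) isomer (2,3-cis, 3,4-trans, 4,5-cis), and "(R)-Tol-BINAP" in step 7 stands for whichever ligand enantiomer gives the S carbinol carbon.

**Step 1**
Reactants: 1 4-bromoresorcinol (4-bromobenzene-1,3-diol); 2 benzyl bromide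
Product: 3 2,4-bis(benzyloxy)-1-bromobenzene
Conditions: BnBr (2.2 equiv), K2CO3 (3 equiv), DMF, 60 °C
Reagents that add atoms: benzyl bromide (second equivalent), BrCc1ccccc1
Why: Double Williamson ether synthesis, in which each of the two phenoxides is benzylated by SN2 on one equivalent of benzyl bromide while the aryl bromide is untouched; no stereocentre is involved.

**Step 2**
Reactants: 4 succinyl chloride; 5 N,O-dimethylhydroxylamine hydrochloride
Product: 6 N,N'-dimethoxy-N,N'-dimethylsuccinamide
Conditions: MeNHOMe·HCl (2.2 equiv), Et3N (4.5 equiv), CH2Cl2, 0 °C to rt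
Reagents that add atoms: N,O-dimethylhydroxylamine hydrochloride (second equivalent), CNOC.Cl
Why: Nucleophilic acyl substitution (Schotten–Baumann-type amidation) at each of the two acid chloride groups, one equivalent of the amine per group, gives the bis-Weinreb amide; no stereocentre is involved.

**Step 3**
Reactants: 3 2,4-bis(benzyloxy)-1-bromobenzene; 6 N,N'-dimethoxy-N,N'-dimethylsuccinamide
Product: 8 1,4-bis[2,4-bis(benzyloxy)phenyl]butane-1,4-dione, via aryl Grignard reagent 7 (not isolated)
Conditions: 3 (2.3 equiv), Mg, LiCl, THF, rt; then 6 (1 equiv), 0 °C to rt; then 1 M HCl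
Reagents that add atoms: 2,4-bis(benzyloxy)-1-bromobenzene (second equivalent), Brc1ccc(OCc2ccccc2)cc1OCc1ccccc1
Why: Grignard formation followed by a twofold Weinreb ketone synthesis, one aryl Grignard unit per amide, in which each amide gives a chelated tetrahedral magnesium adduct that collapses to the aryl ketone only on acidic work-up, so over-addition is avoided; no stereocentre is involved.

**Step 4**
Reactants: 9 4-hydroxybenzaldehyde; 2 benzyl bromide
Product: 10 4-(benzyloxy)benzaldehyde
Conditions: BnBr (1.1 equiv), K2CO3, acetone, reflux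
Reagents that add atoms: none
Why: Williamson ether synthesis on the phenoxide, with the aldehyde inert to carbonate; no stereocentre is involved.

**Step 5**
Reactants: 10 4-(benzyloxy)benzaldehyde; 11 trimethyl orthoformate
Product: 12 1-(benzyloxy)-4-(dimethoxymethyl)benzene
Conditions: TsOH·H2O (cat.), MeOH, rt
Reagents that add atoms: none
Why: Acid-catalysed acetalisation driven by the orthoester gives an aldehyde equivalent that condenses without any metal aldolate, so neither retro-aldol nor a premature racemic ring closure can occur in step 6; no stereocentre is involved.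

**Step 6**
Reactants: 8 1,4-bis[2,4-bis(benzyloxy)phenyl]butane-1,4-dione; 12 1-(benzyloxy)-4-(dimethoxymethyl)benzene
Product: 15 (2E,3E)-1,4-bis[2,4-bis(benzyloxy)phenyl]-2,3-bis[4-(benzyloxy)benzylidene]butane-1,4-dione, via bis(silyl enol ether) 13 (not isolated), via bis(β-methoxy ketone) 14 (not isolated)
Conditions: 12 (2.4 equiv), TMSOTf (3 equiv), i-Pr2NEt (2.6 equiv), CH2Cl2, 0 °C to rt; then DBU, 40 °C
Reagents that add atoms: 1-(benzyloxy)-4-(dimethoxymethyl)benzene (second equivalent), COC(OC)c1ccc(OCc2ccccc2)cc1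
Why: One-pot soft enolisation and twofold Mukaiyama aldol-type addition, each silyl enol ether carbon adding to the oxocarbenium ion from one equivalent of the acetal, then E1cB loss of methanol from each arm, gives the bis-enone; its alkene geometry is of no consequence because all four alkene carbons become sp3 in step 7.

**Step 7**
Reactants: 15 (2E,3E)-1,4-bis[2,4-bis(benzyloxy)phenyl]-2,3-bis[4-(benzyloxy)benzylidene]butane-1,4-dione
Product: 18 (2S,3S,4S,5S)-3,4-bis[2,4-bis(benzyloxy)benzoyl]-2,5-bis[4-(benzyloxy)phenyl]tetrahydrofuran, via β-boryl ketone 16 (not isolated), via β-hydroxy ketone 17 (not isolated)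
Conditions: CuCl (5 mol %), NaOtBu (10 mol %), (R)-Tol-BINAP (6 mol %), B2pin2 (1.05 equiv), MeOH (2 equiv), THF, 0 °C; then NaBO3·4H2O, THF/H2O, rt; then K2CO3, MeOH, rt, stopped once the all-trans isomer dominates
Reagents that add atoms: sodium perborate tetrahydrate NaBO3·4H2O, O.O.O.O.[Na+].[O-]OB=O
Why: Ligand-controlled copper-catalysed asymmetric conjugate borylation of one enone sets the S boron-bearing carbon, perborate oxidation replaces boron by oxygen with retention, and the alkoxide then closes the ring by an intramolecular 5-endo-trig oxa-Michael addition onto the second enone (the mode known for acceptor-substituted homoallylic alkoxides); under carbonate C3 and C4 epimerise by enolisation and C5 by reversible addition, so the three new centres settle into the all-trans arrangement dictated by the fixed carbinol carbon, giving the C2-symmetric (2S,3S,4S,5S) isomer.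

**Step 8**
Reactants: 18 (2S,3S,4S,5S)-3,4-bis[2,4-bis(benzyloxy)benzoyl]-2,5-bis[4-(benzyloxy)phenyl]tetrahydrofuran
Product: 20 (2S,3R,4R,5S)-3,4-bis[2,4-bis(benzyloxy)benzoyl]-2,5-bis[4-(benzyloxy)phenyl]tetrahydrofuran, via dipotassium bis(enolate) 19 (not isolated)
Conditions: KN(SiMe3)2 (2.5 equiv), THF, −78 to −40 °C; then AcOH, THF, −78 °C
Reagents that add atoms: none
Why: Contra-thermodynamic epimerisation by Zimmerman-type kinetic protonation, in which both ketones are enolised so that C3 and C4 become planar while C2 and C5 stay fixed, and each enolate carbon is then protonated from the face opposite the aryl group on its neighbouring ring carbon (the flat acyl group on the other flank being the smaller obstacle), which places each aroyl group cis to the adjacent aryl and trans to the other aroyl, that is 3R,4R.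

**Step 9**
Reactants: 20 (2S,3R,4R,5S)-3,4-bis[2,4-bis(benzyloxy)benzoyl]-2,5-bis[4-(benzyloxy)phenyl]tetrahydrofuran
Product: 21 (2S,3R,4R,5S)-3,4-bis(2,4-dihydroxybenzoyl)-2,5-bis(4-hydroxyphenyl)tetrahydrofuran
Conditions: H2 (1 atm), 10% Pd/C, EtOAc/MeOH, rt
Reagents that add atoms: none
Why: Hydrogenolysis of the six aryl benzyl ethers under neutral conditions, where aryl benzyl ethers cleave much faster than the ring C–O bonds or the deactivated aryl ketones, so the acid- and base-sensitive stereocentres are not touched.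

**Compound list**
1 | 4-bromoresorcinol (4-bromobenzene-1,3-diol) | Oc1ccc(Br)c(O)c1 | starting material
2 | benzyl bromide | BrCc1ccccc1 | starting material
3 | 2,4-bis(benzyloxy)-1-bromobenzene | Brc1ccc(OCc2ccccc2)cc1OCc1ccccc1 | intermediate
4 | succinyl chloride (butanedioyl dichloride) | ClC(=O)CCC(=O)Cl | starting material
5 | N,O-dimethylhydroxylamine hydrochloride | CNOC.Cl | starting material
6 | N,N'-dimethoxy-N,N'-dimethylsuccinamide | CON(C)C(=O)CCC(=O)N(C)OC | intermediate
7 | [2,4-bis(benzyloxy)phenyl]magnesium bromide | Br[Mg]c1ccc(OCc2ccccc2)cc1OCc1ccccc1 | intermediate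
8 | 1,4-bis[2,4-bis(benzyloxy)phenyl]butane-1,4-dione | O=C(CCC(=O)c1ccc(OCc2ccccc2)cc1OCc1ccccc1)c1ccc(OCc2ccccc2)cc1OCc1ccccc1 | intermediate
9 | 4-hydroxybenzaldehyde | O=Cc1ccc(O)cc1 | starting material
10 | 4-(benzyloxy)benzaldehyde | O=Cc1ccc(OCc2ccccc2)cc1 | intermediate
11 | trimethyl orthoformate | COC(OC)OC | starting material
12 | 1-(benzyloxy)-4-(dimethoxymethyl)benzene | COC(OC)c1ccc(OCc2ccccc2)cc1 | intermediate
13 | (1Z,3Z)-1,4-bis[2,4-bis(benzyloxy)phenyl]-1,4-bis(trimethylsilyloxy)buta-1,3-diene | C[Si](C)(C)O/C(c1ccc(OCc2ccccc2)cc1OCc1ccccc1)=C\C=C(/O[Si](C)(C)C)c1ccc(OCc2ccccc2)cc1OCc1ccccc1 | intermediate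
14 | 1,4-bis[2,4-bis(benzyloxy)phenyl]-2,3-bis{[4-(benzyloxy)phenyl](methoxy)methyl}butane-1,4-dione (mixture of diastereomers) | COC(c1ccc(OCc2ccccc2)cc1)C(C(=O)c1ccc(OCc2ccccc2)cc1OCc1ccccc1)C(C(OC)c1ccc(OCc2ccccc2)cc1)C(=O)c1ccc(OCc2ccccc2)cc1OCc1ccccc1 | intermediate
15 | (2E,3E)-1,4-bis[2,4-bis(benzyloxy)phenyl]-2,3-bis[4-(benzyloxy)benzylidene]butane-1,4-dione | O=C(c1ccc(OCc2ccccc2)cc1OCc1ccccc1)/C(=C/c1ccc(OCc2ccccc2)cc1)C(=C/c1ccc(OCc2ccccc2)cc1)\C(=O)c1ccc(OCc2ccccc2)cc1OCc1ccccc1 | intermediate
16 | (E)-1,4-bis[2,4-bis(benzyloxy)phenyl]-2-[4-(benzyloxy)benzylidene]-3-{(S)-[4-(benzyloxy)phenyl](4,4,5,5-tetramethyl-1,3,2-dioxaborolan-2-yl)methyl}butane-1,4-dione (both C3 epimers) | O=C(c1ccc(OCc2ccccc2)cc1OCc1ccccc1)C([C@H](B1OC(C)(C)C(C)(C)O1)c1ccc(OCc2ccccc2)cc1)C(=C/c1ccc(OCc2ccccc2)cc1)\C(=O)c1ccc(OCc2ccccc2)cc1OCc1ccccc1 | intermediate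
17 | (E)-1,4-bis[2,4-bis(benzyloxy)phenyl]-2-[4-(benzyloxy)benzylidene]-3-{(S)-[4-(benzyloxy)phenyl](hydroxy)methyl}butane-1,4-dione (both C3 epimers) | O=C(c1ccc(OCc2ccccc2)cc1OCc1ccccc1)C([C@H](O)c1ccc(OCc2ccccc2)cc1)C(=C/c1ccc(OCc2ccccc2)cc1)\C(=O)c1ccc(OCc2ccccc2)cc1OCc1ccccc1 | intermediate
18 | (2S,3S,4S,5S)-3,4-bis[2,4-bis(benzyloxy)benzoyl]-2,5-bis[4-(benzyloxy)phenyl]tetrahydrofuran (all-trans) | O=C(c1ccc(OCc2ccccc2)cc1OCc1ccccc1)[C@H]1[C@H](C(=O)c2ccc(OCc3ccccc3)cc2OCc2ccccc2)[C@@H](c2ccc(OCc3ccccc3)cc2)O[C@@H]1c1ccc(OCc2ccccc2)cc1 | intermediate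
19 | dipotassium bis(enolate) of 18 (C3 and C4 planar, C2 and C5 as in 18) | [K+].[K+].[O-]C(c1ccc(OCc2ccccc2)cc1OCc1ccccc1)=C1C(=C([O-])c2ccc(OCc3ccccc3)cc2OCc2ccccc2)[C@@H](c2ccc(OCc3ccccc3)cc2)O[C@@H]1c1ccc(OCc2ccccc2)cc1 | intermediate
20 | (2S,3R,4R,5S)-3,4-bis[2,4-bis(benzyloxy)benzoyl]-2,5-bis[4-(benzyloxy)phenyl]tetrahydrofuran (2,3-cis, 3,4-trans, 4,5-cis) | O=C(c1ccc(OCc2ccccc2)cc1OCc1ccccc1)[C@@H]1[C@@H](C(=O)c2ccc(OCc3ccccc3)cc2OCc2ccccc2)[C@@H](c2ccc(OCc3ccccc3)cc2)O[C@@H]1c1ccc(OCc2ccccc2)cc1 | intermediate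
21 | (2S,3R,4R,5S)-3,4-bis(2,4-dihydroxybenzoyl)-2,5-bis(4-hydroxyphenyl)tetrahydrofuran (CNP0237262.3) | O=C(c1ccc(O)cc1O)[C@@H]1[C@@H](C(=O)c2ccc(O)cc2O)[C@@H](c2ccc(O)cc2)O[C@@H]1c1ccc(O)cc1 | target

**Step count**
Total step count: 9.
Longest linear sequence: 6 steps (1, 3, 6, 7, 8, 9; the chains starting at step 2 and at step 4 are no longer).

**Steps most likely to fail, with fallbacks**

Step 8 is the weakest point. The second protonation has to choose between a face flanked by an aryl group and a face flanked by an aroyl group, and the bis-enolate could also open the ring by E1cB. If selectivity is poor, the route leaves from 18. Soft enolisation (TMSOTf, Et3N, CH2Cl2) gives the bis(trimethylsilyl enol ether) F1, which is isolated. It is then protonated under reagent control with phenol as the proton source and a chiral N-triflyl thiophosphoramide Brønsted acid (both enantiomers screened for the matched case). This gives 20, where the route is rejoined; recovered 18 is recycled.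

Step 7 is next. The bis-enone is crowded and cross-conjugated, so the borylation may be slow or poorly enantioselective. The β-hydroxy ketone can lose water back to 15 or undergo retro-aldol cleavage instead of cyclising. Prolonged carbonate treatment can also erode the enantiomeric excess, because a 2,5-cis isomer can reopen at either C–O bond; the equilibration is therefore stopped early and the product checked by chiral HPLC. Any doubly borylated material ends as the diol and converges under the same carbonate treatment. If the borylation fails, the oxygen-bearing centres are set by an aldol reaction instead, starting from 8. The bis(silyl enol ether) 13 is prepared and isolated (TMSOTf, Et3N). A SiCl4/chiral bisphosphoramide-catalysed Mukaiyama aldol addition to two equivalents of aldehyde 10 then gives the C2-symmetric bis-aldol F2 with both carbinol carbons S. K2CO3 in MeOH causes E1cB loss of water from one arm and oxa-Michael closure by the remaining hydroxyl, rejoining the route at 18.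

Step 6 is third. The second condensation creates a tetra-aryl diene and may stall at the mono-benzylidene stage, and acid-promoted cyclisation of the 1,4-diketone to a furan competes if the amine base is consumed. The fallback starts from 8 and builds the alkenes by addition–elimination instead of condensation. Heating 8 with N,N-dimethylformamide dimethyl acetal gives the bis(enaminone) F3. [4-(Benzyloxy)phenyl]magnesium bromide F4 (made from commercial 1-(benzyloxy)-4-bromobenzene and Mg, two equivalents) then adds 1,4 to each enaminone with loss of dimethylamide, giving 15, where the route is rejoined.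

**Further compounds**
F1 | step 8 | bis(trimethylsilyl enol ether) of 18 (C2 and C5 as in 18) | C[Si](C)(C)OC(c1ccc(OCc2ccccc2)cc1OCc1ccccc1)=C1C(=C(O[Si](C)(C)C)c2ccc(OCc3ccccc3)cc2OCc2ccccc2)[C@@H](c2ccc(OCc3ccccc3)cc2)O[C@@H]1c1ccc(OCc2ccccc2)cc1
F2 | step 7 | 1,4-bis[2,4-bis(benzyloxy)phenyl]-2,3-bis{(S)-[4-(benzyloxy)phenyl](hydroxy)methyl}butane-1,4-dione | O=C(c1ccc(OCc2ccccc2)cc1OCc1ccccc1)C([C@H](O)c1ccc(OCc2ccccc2)cc1)C([C@H](O)c1ccc(OCc2ccccc2)cc1)C(=O)c1ccc(OCc2ccccc2)cc1OCc1ccccc1
F3 | step 6 | (2E,3E)-1,4-bis[2,4-bis(benzyloxy)phenyl]-2,3-bis[(dimethylamino)methylidene]butane-1,4-dione | CN(C)/C=C(/C(=O)c1ccc(OCc2ccccc2)cc1OCc1ccccc1)C(=C/N(C)C)\C(=O)c1ccc(OCc2ccccc2)cc1OCc1ccccc1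
F4 | step 6 | [4-(benzyloxy)phenyl]magnesium bromide | Br[Mg]c1ccc(OCc2ccccc2)cc1
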